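The two aryl–carbon bonds at C7 and C7' are cut last. What remains, C7–C8(OH)–C8'–C7' with C9 and C9', is a 2-hydroxysuccinate that (R)-malic acid supplies and that two hydroxymethylations fold into the cis-fused bis-lactone. The key step ionises both anomeric acetates of the 8-O-silyl bis-lactol diacetate and adds two silyl-protected guaiacylzinc units, creating both C–aryl bonds and both benzylic stereocentres at once. It exploits the fold of ring A (O–C7'–C8'–C8–C9) and ring B (O–C7–C8–C8'–C9') about the C8–C8' bond: the oxocarbenium carbons C7 and C7' are open only on the convex face, where the target carries its aryl groups.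

Key step: step 9

Remark: lignan numbering is used (C7/C7' benzylic, C8 carbinol, C8' ring-fusion CH, C9/C9' the OCH2 carbons). Diacetate 12 is assumed to be usable as its anomeric mixture, because both anomeric carbons become planar before the aryl groups add. The arylzinc is used in excess and freed of THF so that the Lewis acid is not tied up by the solvent.

Step 1
Reactants: 1 (R)-malic acid; 2 pivalaldehyde
Product: 3 [(2R,4R)-2-tert-butyl-5-oxo-1,3-dioxolan-4-yl]acetic acid (cis acetal)
Conditions: 4-MeC6H4SO3H·H2O (cat.), H2SO4 (cat.), pentane, reflux, Dean–Stark; crystallisation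
Reagents that add atoms: none
Why: Acid-catalysed acetalisation of the α-hydroxy acid unit (dioxolanone formation) closes the five-membered ring in preference to the six-membered alternative through the distal carboxyl group, and under these equilibrating conditions the cis acetal, with tert-butyl and CH2CO2H on the same face, should predominate and crystallise, so the new acetal centre is set by the malic acid carbinol centre (the future C8).

Step 2
Reactants: 3 [(2R,4R)-2-tert-butyl-5-oxo-1,3-dioxolan-4-yl]acetic acid; 4 formaldehyde (gas from cracked paraformaldehyde)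
Product: 6 (2R,5S)-2-tert-butyl-1,3,7-trioxaspiro[4.4]nonane-4,8-dione, via hydroxymethyl dioxolanone acid 5 (not isolated)
Conditions: LiN(SiMe3)2 (2.2 equiv), THF, −78 °C; CH2O (g), −78 → −40 °C; 1 M HCl; then 4-MeC6H4SO3H·H2O (cat.), CH2Cl2, rt
Reagents that add atoms: none
Why: Aldol addition under self-regeneration of stereocentres, in which the dilithium carboxylate–enolate retains only the acetal centre and its tert-butyl group sends formaldehyde to the opposite face, so that C9 takes the place of the former hydrogen and C8 becomes quaternary with the required configuration, after which acid-catalysed lactonisation of the γ-hydroxy acid joins O9 to C7' (the lactone form of ring A).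

Step 3
Reactants: 6 (2R,5S)-2-tert-butyl-1,3,7-trioxaspiro[4.4]nonane-4,8-dione
Product: 7 methyl (3S)-3-hydroxy-5-oxotetrahydrofuran-3-carboxylate
Conditions: MeOH, 4-MeC6H4SO3H·H2O (0.1 equiv), reflux; evaporation from toluene
Reagents that add atoms: methanol, CO
Why: Acid-catalysed methanolysis (transacetalisation and esterification) removes the pivalaldehyde acetal, which frees the C8 hydroxyl and leaves C7 as its methyl ester, while the γ-lactone recloses on evaporation because it is the only ring that the C9 oxygen can form and the quaternary C8 cannot epimerise.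

Step 4
Reactants: 7 methyl (3S)-3-hydroxy-5-oxotetrahydrofuran-3-carboxylate; 4 formaldehyde (gas)
Product: 9 (1S,5S)-1-hydroxy-3,7-dioxabicyclo[3.3.0]octane-2,6-dione, via hydroxymethyl lactone ester 8 (not isolated)
Conditions: LiN(iPr)2 (2.3 equiv), THF, −78 °C; CH2O (g), −78 → −40 °C; HCl in Et2O; then 4-MeC6H4SO3H·H2O (cat.), toluene, 60 °C
Reagents that add atoms: none
Why: Fráter–Seebach-type aldol of the β-hydroxy lactone dianion, whose alkoxide cannot be eliminated and directs formaldehyde to the face of C8' remote from it, which puts C9' cis to the C7 ester so that lactonisation closes ring B as the cis-fused bis-lactone; C8' is thereby set by C8, and because C8' is enolisable and only the cis arrangement can lactonise, the bicycle is also the thermodynamic sink.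

Step 5
Reactants: 9 (1S,5S)-1-hydroxy-3,7-dioxabicyclo[3.3.0]octane-2,6-dione
Product: 10 (1S,5S)-1-(triethylsilyloxy)-3,7-dioxabicyclo[3.3.0]octane-2,6-dione
Conditions: Et3SiOTf, 2,6-lutidine, CH2Cl2, −78 → 0 °C
Reagents that add atoms: triethylsilyl trifluoromethanesulfonate, CC[Si](CC)(CC)OS(=O)(=O)C(F)(F)F
Why: Silylation of the hindered tertiary alcohol with a silyl triflate and a non-nucleophilic pyridine base installs a group on O8 that cannot bridge to C7, is small enough to leave the convex face open and falls to fluoride together with the aryl silyl ethers, and no stereocentre is at risk because C8' can only reprotonate to the cis-fused bicycle.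

Step 6
Reactants: 10 (1S,5S)-1-(triethylsilyloxy)-3,7-dioxabicyclo[3.3.0]octane-2,6-dione
Product: 12 (1S,5S)-1-(triethylsilyloxy)-3,7-dioxabicyclo[3.3.0]octane-2,6-diyl diacetate (anomeric mixture), via bis(diisobutylaluminium) lactolate 11 (not isolated)
Conditions: iBu2AlH (2.4 equiv), CH2Cl2, −78 °C; then pyridine, 4-(dimethylamino)pyridine, Ac2O, −78 → 0 °C
Reagents that add atoms: acetic anhydride, CC(=O)OC(C)=O
Why: One-pot reductive acetylation, in which iBu2AlH adds once to each lactone carbonyl at −78 °C and the persistent aluminium hemiacetals are acylated in situ, should give the bis(α-acetoxy ether) without liberating the lactols or their ring-opened aldehydes, leaves C8 and C8' untouched and produces anomeric centres whose configuration does not matter.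

Step 7
Reactants: 13 4-bromo-2-methoxyphenol
Product: 14 (4-bromo-2-methoxyphenoxy)(tert-butyl)dimethylsilane
Conditions: tBuMe2SiCl, imidazole, DMF, rt
Reagents that add atoms: tert-butyldimethylsilyl chloride, CC(C)(C)[Si](C)(C)Cl
Why: Routine silylation of a phenol (silyl chloride, imidazole) masks the acidic OH as an ether that survives organomagnesium and organozinc formation and is removed by fluoride in the last step.

Step 8
Reactants: 14 (4-bromo-2-methoxyphenoxy)(tert-butyl)dimethylsilane
Product: 16 [4-(tert-butyldimethylsilyloxy)-3-methoxyphenyl]zinc bromide (titrated solution), via arylmagnesium bromide 15 (not isolated)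
Conditions: Mg turnings, THF, 40 °C; then ZnBr2 (1.0 equiv), THF, 0 °C → rt
Reagents that add atoms: zinc dibromide, Br[Zn]Br
Why: Magnesium insertion into the aryl–bromine bond followed by transmetallation to zinc gives an aryl nucleophile that is mild enough to coexist with BF3·OEt2 and anomeric acetates.

Step 9
Reactants: 12 (1S,5S)-1-(triethylsilyloxy)-3,7-dioxabicyclo[3.3.0]octane-2,6-diyl diacetate; 16 [4-(tert-butyldimethylsilyloxy)-3-methoxyphenyl]zinc bromide (5 equiv)
Product: 17 (1S,2R,5R,6S)-2,6-bis[4-(tert-butyldimethylsilyloxy)-3-methoxyphenyl]-1-(triethylsilyloxy)-3,7-dioxabicyclo[3.3.0]octane (both aryl groups exo; lignan descriptors 7R,8S,7'S,8'R)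
Conditions: 16 (THF exchanged for toluene), BF3·OEt2 (3 equiv), CH2Cl2/toluene, −78 → −20 °C
Reagents that add atoms: none
Why: BF3·OEt2 activates the anomeric acetates one after the other, the ring oxygen expels each as it leaves, and the aryl group passes from zinc to the oxocarbenium carbon, first at C7' and then at the more hindered, inductively deactivated C7, which forms the C7'–aryl and C7–aryl bonds. The closest known reaction type is the Lewis-acid-promoted substitution of lactol acetates and glycosyl donors by organozinc reagents that is used for C-aryl glycosides. No ring is closed, because rings A and B are already in place. At C7' the configuration is controlled by the cis ring fusion, since ring B lies under the concave face and the aryl group must enter exo, cis to H8'. At C7 ring A shields the concave face in the same way, and the silyl ether on O8, which unlike an acyloxy group cannot bridge to C7, leaves the convex face open, so the aryl group ends up cis to O8. The step needs exo attack twice and ionisation of the acetates in preference to the benzylic C–O bonds of the product, which the folded bicycle, the better leaving group, the low temperature and the silyl-capped, less electron-releasing phenol oxygens should secure.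

Step 10
Reactants: 17 (1S,2R,5R,6S)-2,6-bis[4-(tert-butyldimethylsilyloxy)-3-methoxyphenyl]-1-(triethylsilyloxy)-3,7-dioxabicyclo[3.3.0]octane
Product: 18 8-hydroxypinoresinol, (1S,2R,5R,6S)-2,6-bis(4-hydroxy-3-methoxyphenyl)-3,7-dioxabicyclo[3.3.0]octan-1-ol
Conditions: Bu4NF (4 equiv), AcOH (4 equiv), THF, 0 °C → rt
Reagents that add atoms: none
Why: Fluoride-induced desilylation, driven by Si–F bond formation, cleaves the two aryl silyl ethers and the tertiary triethylsilyl ether in one operation, the acetic acid buffer keeping the liberated phenols protonated so that no quinone methide can open the benzylic ethers and none of the four stereocentres is disturbed.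

Compound list
1 | (R)-malic acid | OC(=O)C[C@@H](O)C(=O)O | starting material
2 | pivalaldehyde | CC(C)(C)C=O | starting material
3 | [(2R,4R)-2-tert-butyl-5-oxo-1,3-dioxolan-4-yl]acetic acid (cis) | CC(C)(C)[C@@H]1O[C@H](CC(=O)O)C(=O)O1 | intermediate
4 | formaldehyde | C=O | starting material
5 | [(2R,4S)-2-tert-butyl-4-(hydroxymethyl)-5-oxo-1,3-dioxolan-4-yl]acetic acid (CH2OH trans to tert-butyl) | CC(C)(C)[C@@H]1O[C@](CO)(CC(=O)O)C(=O)O1 | intermediate
6 | (2R,5S)-2-tert-butyl-1,3,7-trioxaspiro[4.4]nonane-4,8-dione | CC(C)(C)[C@@H]1O[C@@]2(COC(=O)C2)C(=O)O1 | intermediate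
7 | methyl (3S)-3-hydroxy-5-oxotetrahydrofuran-3-carboxylate | COC(=O)[C@@]1(O)COC(=O)C1 | intermediate
8 | methyl (3S,4S)-3-hydroxy-4-(hydroxymethyl)-5-oxotetrahydrofuran-3-carboxylate (CH2OH cis to CO2Me) | COC(=O)[C@@]1(O)COC(=O)[C@H]1CO | intermediate
9 | (1S,5S)-1-hydroxy-3,7-dioxabicyclo[3.3.0]octane-2,6-dione (cis-fused) | O=C1OC[C@]2(O)C(=O)OC[C@H]12 | intermediate
10 | (1S,5S)-1-(triethylsilyloxy)-3,7-dioxabicyclo[3.3.0]octane-2,6-dione | O=C1OC[C@]2(O[Si](CC)(CC)CC)C(=O)OC[C@H]12 | intermediate
11 | (1S,5S)-2,6-bis(diisobutylaluminiooxy)-1-(triethylsilyloxy)-3,7-dioxabicyclo[3.3.0]octane (anomeric centres unassigned) | CC(C)C[Al](CC(C)C)OC1OC[C@]2(O[Si](CC)(CC)CC)C(O[Al](CC(C)C)CC(C)C)OC[C@H]12 | intermediate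
12 | (1S,5S)-1-(triethylsilyloxy)-3,7-dioxabicyclo[3.3.0]octane-2,6-diyl diacetate (anomeric mixture) | CC(=O)OC1OC[C@]2(O[Si](CC)(CC)CC)C(OC(C)=O)OC[C@H]12 | intermediate
13 | 4-bromo-2-methoxyphenol | COc1cc(Br)ccc1O | starting material
14 | (4-bromo-2-methoxyphenoxy)(tert-butyl)dimethylsilane | COc1cc(Br)ccc1O[Si](C)(C)C(C)(C)C | intermediate
15 | [4-(tert-butyldimethylsilyloxy)-3-methoxyphenyl]magnesium bromide | COc1cc([Mg]Br)ccc1O[Si](C)(C)C(C)(C)C | intermediate
16 | [4-(tert-butyldimethylsilyloxy)-3-methoxyphenyl]zinc bromide | COc1cc([Zn]Br)ccc1O[Si](C)(C)C(C)(C)C | intermediate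
17 | (1S,2R,5R,6S)-2,6-bis[4-(tert-butyldimethylsilyloxy)-3-methoxyphenyl]-1-(triethylsilyloxy)-3,7-dioxabicyclo[3.3.0]octane | COc1cc([C@H]2OC[C@]3(O[Si](CC)(CC)CC)[C@@H](c4ccc(O[Si](C)(C)C(C)(C)C)c(OC)c4)OC[C@H]23)ccc1O[Si](C)(C)C(C)(C)C | intermediate
18 | 8-hydroxypinoresinol, (7R,8S,7'S,8'R) | COc1cc([C@H]2OC[C@]3(O)[C@@H](c4ccc(O)c(OC)c4)OC[C@H]23)ccc1O | target

Total step count: 10. Longest linear sequence: 8 steps (steps 1–6, 9 and 10, from (R)-malic acid); the aryl branch contributes steps 7 and 8.

Steps most likely to fail

Step 9. The substitution may stop after the first arylation because the C7 acetate ionises slowly next to the silyloxy-bearing quaternary C8. Aryl transfer at C7 may also occur partly from the concave face, since the O8 silyl group sits on the convex side. A third risk is that the Lewis acid reopens the new electron-rich benzylic ethers and scrambles C7/C7'. The fallback attaches the aryl groups by carbonyl addition and sets the benzylic centres in a ring closure. It sets out from bis-lactone 10 and aryl bromide 14. Bromine–lithium exchange of 14 (nBuLi, THF, −78 °C) gives [4-(tert-butyldimethylsilyloxy)-3-methoxyphenyl]lithium F1. F1 adds once to each lactone carbonyl of 10 at −78 °C to give the 2,6-diaryl bis-hemiketal F2. NaBH4 in MeOH at 0 °C reduces the ring-opened aryl ketone form of F2 to the 1,4-diaryl-2,3-bis(hydroxymethyl)-2-(triethylsilyloxy)butane-1,4-diol F3, whose benzylic configuration is irrelevant. Catalytic (+)-camphor-10-sulfonic acid in CH2Cl2 at 0 °C should then ionise the two benzylic alcohols, and the C9' and C9 hydroxyls close rings B and A with the aryl groups settling exo, as in the classical cyclodehydration route to furofuran lignans. The route is rejoined at 17.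

Step 4. The aldol with gaseous formaldehyde may give low conversion through oligomerisation of the electrophile or retro-aldol on warming. The hydroxymethyl lactone may also dehydrate to the α-methylene lactone, or ring closure may remain incomplete. The fallback introduces C9' as a protected carbon electrophile and sets out from 7. The same dianion (LiN(iPr)2, THF/DMPU, −78 °C) is alkylated with benzyl chloromethyl ether in a Fráter–Seebach alkylation, trans to the alkoxide, to give methyl (3S,4S)-4-(benzyloxymethyl)-3-hydroxy-5-oxotetrahydrofuran-3-carboxylate F4. Hydrogenolysis (H2, Pd/C, EtOAc) should free the primary alcohol 8, and 4-MeC6H4SO3H·H2O in warm toluene closes ring B. The route is rejoined at 9.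

Step 2. The carboxylate–enolate dianion may add sluggishly to formaldehyde, or the adduct may be lost through hemiformal oligomers and retro-aldol before lactonisation. The fallback sets out from 3. Its dianion (LiN(SiMe3)2, THF, −78 °C) is alkylated with benzyl chloromethyl ether, an alkyl-halide alkylation under the same tert-butyl facial control, to give [(2R,4S)-4-(benzyloxymethyl)-2-tert-butyl-5-oxo-1,3-dioxolan-4-yl]acetic acid F5. Hydrogenolysis (H2, Pd/C, EtOAc) should give hydroxy acid 5, which lactonises under 4-MeC6H4SO3H·H2O. The route is rejoined at 6.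

Further compounds
F1 | step 9 | [4-(tert-butyldimethylsilyloxy)-3-methoxyphenyl]lithium | COc1cc([Li])ccc1O[Si](C)(C)C(C)(C)C
F2 | step 9 | 2,6-bis[4-(tert-butyldimethylsilyloxy)-3-methoxyphenyl]-1-(triethylsilyloxy)-3,7-dioxabicyclo[3.3.0]octane-2,6-diol (ring-fusion centres as in 10, hemiketal centres unassigned) | COc1cc(C2(O)OC[C@]3(O[Si](CC)(CC)CC)C(O)(c4ccc(O[Si](C)(C)C(C)(C)C)c(OC)c4)OC[C@H]23)ccc1O[Si](C)(C)C(C)(C)C
F3 | step 9 | 1,4-bis[4-(tert-butyldimethylsilyloxy)-3-methoxyphenyl]-2,3-bis(hydroxymethyl)-2-(triethylsilyloxy)butane-1,4-diol (C8 and C8' as in 10, benzylic carbinols unassigned) | COc1cc(C(O)[C@@H](CO)[C@@](CO)(O[Si](CC)(CC)CC)C(O)c2ccc(O[Si](C)(C)C(C)(C)C)c(OC)c2)ccc1O[Si](C)(C)C(C)(C)C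
F4 | step 4 | methyl (3S,4S)-4-(benzyloxymethyl)-3-hydroxy-5-oxotetrahydrofuran-3-carboxylate | COC(=O)[C@@]1(O)COC(=O)[C@H]1COCc1ccccc1
F5 | step 2 | [(2R,4S)-4-(benzyloxymethyl)-2-tert-butyl-5-oxo-1,3-dioxolan-4-yl]acetic acid | CC(C)(C)[C@@H]1O[C@](COCc2ccccc2)(CC(=O)O)C(=O)O1
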